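**Plan**
- Retrosynthesis: the chalcone C=C is cut first (Wittig, aldehyde 13 + acylphosphorane 16). C2–H is then traced back to C2–B, and the C2–aryl and C3–C(=O) bonds are cut together, leaving a benzofuran, an arylboronic ester and an aroyl chloride.
- Enabling feature: in benzofuran the O1–C2=C3 unit is an enol ether inside a weakly aromatic furan ring. With a four-coordinate boron on C2, C3 is nucleophilic and C2 accepts a group migrating from boron.
- Forward: no ring is built. The benzofuran bicycle is bought (1) and its furan ring is dearomatised in step 6, where 2, 4 and 8 are joined. Then B→H at C2, acetal→CHO, Wittig chain extension and removal of five MOM groups follow.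
- Stereochemistry: C3 (S) comes from the chiral ligand on aroylpalladium. C2 (S) follows from the anti 1,2-shift (aryl trans to aroyl) and is kept by stereoretentive protodeboronation. The E-alkene comes from the stabilised ylide.
- Both aroyl units come from the one acid chloride 8.

Key step: step 6

Assumption: which antipode of the bisphosphine L* leads to the (2S,3S) series cannot be predicted and is fixed in a first small-scale run; the route is written for that antipode.

Step 1
Reactants: 1 benzofuran-5-carbaldehyde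
Product: 2 2-(1-benzofuran-5-yl)-1,3-dioxolane
Conditions: ethylene glycol, p-TsOH·H2O (cat.), toluene, reflux, azeotropic removal of water
Reagents that add atoms: ethylene glycol, OCCO
Why: Acid-catalysed acetalisation masks the aldehyde as a dioxolane that is inert to n-BuLi and to the boronate chemistry of step 6.

Step 2
Reactants: 3 4-(4,4,5,5-tetramethyl-1,3,2-dioxaborolan-2-yl)phenol
Product: 4 2-[4-(methoxymethoxy)phenyl]-4,4,5,5-tetramethyl-1,3,2-dioxaborolane
Conditions: MOMCl, i-Pr2NEt, CH2Cl2, 0 °C → rt
Reagents that add atoms: chloromethyl methyl ether (MOMCl), COCCl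
Why: Williamson-type O-alkylation of the phenol under amine base leaves the pinacol boronate untouched and removes the acidic proton that would quench the lithiated benzofuran.

Step 3
Reactants: 5 methyl 2,4-dihydroxybenzoate
Product: 6 methyl 2,4-bis(methoxymethoxy)benzoate
Conditions: NaH, MOMCl, DMF, 0 °C → rt
Reagents that add atoms: chloromethyl methyl ether (MOMCl), COCCl
Why: Williamson ether synthesis on the bis-phenoxide; NaH also deprotonates the hydrogen-bonded 2-OH, so both hydroxyls are alkylated while the ester stays intact.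

Step 4
Reactants: 6 methyl 2,4-bis(methoxymethoxy)benzoate
Product: 7 2,4-bis(methoxymethoxy)benzoic acid
Conditions: LiOH, THF–MeOH–H2O, 50 °C; then cold 1 M HCl to pH 4, immediate extraction
Reagents that add atoms: lithium hydroxide, [Li+].[OH-]
Why: Ester saponification (BAc2); the acetal-type MOM ethers are stable to hydroxide and to the brief cold acidification.

Step 5
Reactants: 7 2,4-bis(methoxymethoxy)benzoic acid
Product: 8 2,4-bis(methoxymethoxy)benzoyl chloride (volatiles removed, used the same day without purification)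
Conditions: 1-chloro-N,N,2-trimethylprop-1-en-1-amine (1.0 equiv), CH2Cl2, 0 °C → rt
Reagents that add atoms: 1-chloro-N,N,2-trimethylprop-1-en-1-amine, CC(C)=C(Cl)N(C)C
Why: Neutral acid chloride formation with an α-chloroenamine: the acid adds to the keteniminium form of the reagent and chloride displaces the amide, so no HCl is set free and the MOM ethers should survive.

Step 6
Reactants: 2 2-(1-benzofuran-5-yl)-1,3-dioxolane; 4 2-[4-(methoxymethoxy)phenyl]-4,4,5,5-tetramethyl-1,3,2-dioxaborolane; 8 2,4-bis(methoxymethoxy)benzoyl chloride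
Product: 11 [(2S,3S)-5-(1,3-dioxolan-2-yl)-2-[4-(methoxymethoxy)phenyl]-2-(4,4,5,5-tetramethyl-1,3,2-dioxaborolan-2-yl)-2,3-dihydro-1-benzofuran-3-yl][2,4-bis(methoxymethoxy)phenyl]methanone (aryl trans to aroyl; boron cis to aroyl), via 2-lithiobenzofuran acetal 9 (not isolated), via lithium boronate 10 (not isolated)
Conditions: n-BuLi, THF, −78 °C; 4, −78 °C → rt; then Pd2(dba)3 (2.5 mol %), L* (MandyPhos-type ferrocenyl bisphosphine, 6 mol %), 8 (slow addition), THF, −20 °C → rt
Reagents that add atoms: none
Why: Proposed new method: oxidative addition of Pd(0)–L* into the C–Cl bond of 8 should give a chiral aroylpalladium(II) species that binds the C2=C3 π bond of boronate 10 at C3; the 4-(methoxymethoxy)phenyl group then shifts from boron to C2 on the face opposite palladium (1,2-metallate shift), and C–C reductive elimination with retention joins C3 to the aroyl carbon. The closest known reactions are the palladium-catalysed enantioselective three-component coupling of indol-2-yl boronates with allylic electrophiles and the conjunctive cross-coupling of alkenyl boronates; neither has been shown with benzofuran-2-yl boronates or acyl electrophiles. No ring closes; the furan ring is only dearomatised across C2–C3. C3 (S) is set by the face of the enol-ether π bond that the ligand-bound aroylpalladium takes, and C2 (S) follows from it because the migration is strictly anti, which places aryl trans to aroyl and boron cis to aroyl. The step needs the metallate shift to win over direct boron-to-palladium transfer (Suzuki-type ketone formation) and over uncatalysed C3 acylation; the coordinatively saturated pinacol boronate under anhydrous conditions, the high C3 nucleophilicity conferred by the ring oxygen, the electron-rich and therefore sluggish aroyl chloride added slowly at low temperature, and a wide-bite-angle bisphosphine should favour this.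

Step 7
Reactants: 11 the (2S,3S) C2-boronic ester
Product: 12 [(2S,3S)-5-(1,3-dioxolan-2-yl)-2-[4-(methoxymethoxy)phenyl]-2,3-dihydro-1-benzofuran-3-yl][2,4-bis(methoxymethoxy)phenyl]methanone (2,3-trans)
Conditions: CsF, H2O (1.1 equiv), 1,4-dioxane, 45 °C
Reagents that add atoms: none
Why: Fluoride-promoted protodeboronation of a tertiary benzylic pinacol boronic ester, a reaction type that proceeds with retention because water bound to the fluoroborate delivers the proton to the face from which boron departs; C2 should therefore keep its aryl group trans to the C3 aroyl group, and the low-water, weakly basic medium disfavours enolisation at C3.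

Step 8
Reactants: 12 the (2S,3S) dioxolane
Product: 13 (2S,3S)-3-[2,4-bis(methoxymethoxy)benzoyl]-2-[4-(methoxymethoxy)phenyl]-2,3-dihydro-1-benzofuran-5-carbaldehyde
Conditions: AcOH–THF–H2O (3:1:1), 40 °C
Reagents that add atoms: water, O
Why: Acid-catalysed acetal hydrolysis; the dioxolane of a para-oxygenated benzaldehyde ionises far more easily than aryl MOM ethers, and dilute acetic acid does not enolise the C3 ketone.

Step 9
Reactants: 8 2,4-bis(methoxymethoxy)benzoyl chloride; 14 methyltriphenylphosphonium bromide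
Product: 16 1-[2,4-bis(methoxymethoxy)phenyl]-2-(triphenyl-λ5-phosphanylidene)ethan-1-one, via methylenetriphenylphosphorane 15 (not isolated)
Conditions: 14 (2.1 equiv), n-BuLi (2.05 equiv), THF, 0 °C; then 8, −78 °C → rt
Reagents that add atoms: none
Why: C-acylation of the non-stabilised ylide followed by transylidation (the second equivalent of 15 deprotonates the acylphosphonium salt) is the standard route to acyl-stabilised phosphoranes.

Step 10
Reactants: 13 the (2S,3S) aldehyde; 16 the acylphosphorane
Product: 17 (E)-3-{(2S,3S)-3-[2,4-bis(methoxymethoxy)benzoyl]-2-[4-(methoxymethoxy)phenyl]-2,3-dihydro-1-benzofuran-5-yl}-1-[2,4-bis(methoxymethoxy)phenyl]prop-2-en-1-one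
Conditions: toluene, 90 °C
Reagents that add atoms: none
Why: Wittig olefination with an acyl-stabilised ylide is E-selective and needs no added base, so the enolisable β-aryloxy ketone at C3 should not epimerise, and the hindered C3 ketone is inert to the stabilised ylide.

Step 11
Reactants: 17 the penta-MOM chalcone
Product: 18 (E)-3-[(2S,3S)-3-(2,4-dihydroxybenzoyl)-2-(4-hydroxyphenyl)-2,3-dihydro-1-benzofuran-5-yl]-1-(2,4-dihydroxyphenyl)prop-2-en-1-one (CNP0288976.2)
Conditions: HCl (1.25 M in MeOH), 35 °C
Reagents that add atoms: none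
Why: Acid-catalysed transacetalisation to methanol cleaves all five aryl MOM ethers; the trans-2,3 arrangement is the thermodynamically preferred one and 2',4'-dihydroxychalcones are isolable from such conditions at mild temperature.

**Compound list**
1 | benzofuran-5-carbaldehyde | O=Cc1ccc2occc2c1 | starting material
2 | 2-(1-benzofuran-5-yl)-1,3-dioxolane | C1COC(O1)c1ccc2occc2c1 | intermediate
3 | 4-(4,4,5,5-tetramethyl-1,3,2-dioxaborolan-2-yl)phenol | Oc1ccc(B2OC(C)(C)C(C)(C)O2)cc1 | starting material
4 | 2-[4-(methoxymethoxy)phenyl]-4,4,5,5-tetramethyl-1,3,2-dioxaborolane | COCOc1ccc(B2OC(C)(C)C(C)(C)O2)cc1 | intermediate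
5 | methyl 2,4-dihydroxybenzoate | COC(=O)c1ccc(O)cc1O | starting material
6 | methyl 2,4-bis(methoxymethoxy)benzoate | COCOc1ccc(C(=O)OC)c(OCOC)c1 | intermediate
7 | 2,4-bis(methoxymethoxy)benzoic acid | COCOc1ccc(C(O)=O)c(OCOC)c1 | intermediate
8 | 2,4-bis(methoxymethoxy)benzoyl chloride | COCOc1ccc(C(Cl)=O)c(OCOC)c1 | intermediate
9 | [5-(1,3-dioxolan-2-yl)-1-benzofuran-2-yl]lithium | [Li]c1cc2cc(C3OCCO3)ccc2o1 | intermediate
10 | lithium [5-(1,3-dioxolan-2-yl)-1-benzofuran-2-yl][4-(methoxymethoxy)phenyl](pinacolato)borate | [Li+].COCOc1ccc(cc1)[B-]1(OC(C)(C)C(C)(C)O1)c1cc2cc(C3OCCO3)ccc2o1 | intermediate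
11 | [(2S,3S)-5-(1,3-dioxolan-2-yl)-2-[4-(methoxymethoxy)phenyl]-2-(4,4,5,5-tetramethyl-1,3,2-dioxaborolan-2-yl)-2,3-dihydro-1-benzofuran-3-yl][2,4-bis(methoxymethoxy)phenyl]methanone | C1COC(O1)c1ccc2c(c1)[C@H](C(=O)c1ccc(OCOC)cc1OCOC)[C@@](B1OC(C)(C)C(C)(C)O1)(c1ccc(OCOC)cc1)O2 | intermediate
12 | [(2S,3S)-5-(1,3-dioxolan-2-yl)-2-[4-(methoxymethoxy)phenyl]-2,3-dihydro-1-benzofuran-3-yl][2,4-bis(methoxymethoxy)phenyl]methanone | C1COC(O1)c1ccc2c(c1)[C@H](C(=O)c1ccc(OCOC)cc1OCOC)[C@@H](c1ccc(OCOC)cc1)O2 | intermediate
13 | (2S,3S)-3-[2,4-bis(methoxymethoxy)benzoyl]-2-[4-(methoxymethoxy)phenyl]-2,3-dihydro-1-benzofuran-5-carbaldehyde | O=Cc1ccc2c(c1)[C@H](C(=O)c1ccc(OCOC)cc1OCOC)[C@@H](c1ccc(OCOC)cc1)O2 | intermediate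
14 | methyltriphenylphosphonium bromide | C[P+](c1ccccc1)(c1ccccc1)c1ccccc1.[Br-] | starting material
15 | methylenetriphenylphosphorane | C=P(c1ccccc1)(c1ccccc1)c1ccccc1 | intermediate
16 | 1-[2,4-bis(methoxymethoxy)phenyl]-2-(triphenyl-λ5-phosphanylidene)ethan-1-one | COCOc1ccc(C(=O)C=P(c2ccccc2)(c2ccccc2)c2ccccc2)c(OCOC)c1 | intermediate
17 | (E)-3-{(2S,3S)-3-[2,4-bis(methoxymethoxy)benzoyl]-2-[4-(methoxymethoxy)phenyl]-2,3-dihydro-1-benzofuran-5-yl}-1-[2,4-bis(methoxymethoxy)phenyl]prop-2-en-1-one | O=C(/C=C/c1ccc2c(c1)[C@H](C(=O)c1ccc(OCOC)cc1OCOC)[C@@H](c1ccc(OCOC)cc1)O2)c1ccc(OCOC)cc1OCOC | intermediate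
18 | (E)-3-[(2S,3S)-3-(2,4-dihydroxybenzoyl)-2-(4-hydroxyphenyl)-2,3-dihydro-1-benzofuran-5-yl]-1-(2,4-dihydroxyphenyl)prop-2-en-1-one | O=C(/C=C/c1ccc2c(c1)[C@H](C(=O)c1ccc(O)cc1O)[C@@H](c1ccc(O)cc1)O2)c1ccc(O)cc1O | target

Total step count: 11. Longest linear sequence: 8 steps (5 → 6 → 7 → 8 → 11 → 12 → 13 → 17 → 18; steps 3, 4, 5, 6, 7, 8, 10, 11).

**Steps most likely to fail**

Step 6 (Proposed new method). The aroylpalladium intermediate may take the benzofuranyl or aryl group from boron by direct boron-to-palladium transfer instead of triggering the 1,2-shift. The acid chloride may also acylate the boronate without the catalyst, so that the product forms with low enantiomeric purity, and decarbonylation of the aroylpalladium is a further drain. The fallback uses known chemistry (rhodium-carbenoid C–H insertion), sets out from 8 and comes back at 13. Acid chloride 8 is treated with trimethylsilyldiazomethane (Et3N, MeCN–THF, 0 °C) to give the diazomethyl ketone 1-[2,4-bis(methoxymethoxy)phenyl]-2-diazoethan-1-one F1. Commercial 4-hydroxy-3-iodobenzaldehyde is etherified with 4-(methoxymethoxy)benzyl alcohol (Mitsunobu reaction, PPh3, DIAD, THF) to 3-iodo-4-{[4-(methoxymethoxy)phenyl]methoxy}benzaldehyde F2. Palladium-catalysed C–H arylation of the acyldiazomethane (Pd(PPh3)4, Ag2CO3, Et3N, toluene, rt) joins F1 and F2 with the diazo group intact to the α-aryl-α-diazo ketone 1-[2,4-bis(methoxymethoxy)phenyl]-2-diazo-2-(5-formyl-2-{[4-(methoxymethoxy)phenyl]methoxy}phenyl)ethan-1-one F3. A chiral dirhodium(II) carboxylate (Rh2(PTTL)4, the enantiomer that leads to (2S,3R)-F4 being chosen by trial; toluene, low temperature) should effect intramolecular carbenoid insertion into the benzylic ether C–H bond. This closes the five-membered ring and sets C2, giving the cis aldehyde (2S,3R)-3-[2,4-bis(methoxymethoxy)benzoyl]-2-[4-(methoxymethoxy)phenyl]-2,3-dihydro-1-benzofuran-5-carbaldehyde F4. Catalytic DBU (CH2Cl2, rt) then epimerises C3 to the trans aldehyde 13.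

Step 7. C2 may lose its configuration if a planarised α-oxybenzyl anion is protonated from the face opposite the aroyl group. Fluoride may also enolise C3, after which the ring opens by β-elimination of the phenoxide. The fallback sets out from 2, 4 and 8 and comes back at 12. It accepts inversion at C2 and corrects at C3. Step 6 is run with the mirror-image ligand to give the enantiomeric boronic ester [(2R,3R)-5-(1,3-dioxolan-2-yl)-2-[4-(methoxymethoxy)phenyl]-2-(4,4,5,5-tetramethyl-1,3,2-dioxaborolan-2-yl)-2,3-dihydro-1-benzofuran-3-yl][2,4-bis(methoxymethoxy)phenyl]methanone F5. The C–B bond is then cleaved by a radical path (amine-activated boronate, photoredox oxidation under blue light, aryl thiol as hydrogen-atom donor). Hydrogen should reach the planar C2 radical from the face opposite the C3 aroyl group, giving the cis compound [(2S,3R)-5-(1,3-dioxolan-2-yl)-2-[4-(methoxymethoxy)phenyl]-2,3-dihydro-1-benzofuran-3-yl][2,4-bis(methoxymethoxy)phenyl]methanone F6. Catalytic DBU then epimerises C3 to the thermodynamically preferred trans isomer 12.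

Step 11. During the long acid exposure needed for five acetals, the 2'-hydroxychalcone may close to the flavanone, methanol may add to the enone, and the C2–O bond next to the freed 4-hydroxyphenyl group may ionise and epimerise. The fallback sets out from 13 and comes back at 18. It removes the acetals before the enone exists and makes the olefination the last step. Aldehyde 13 is treated with methanolic HCl (three acetals only) to give (2S,3S)-3-(2,4-dihydroxybenzoyl)-2-(4-hydroxyphenyl)-2,3-dihydro-1-benzofuran-5-carbaldehyde F7. Commercial 2-chloro-1-(2,4-dihydroxyphenyl)ethan-1-one and PPh3 (MeCN, reflux) give [2-(2,4-dihydroxyphenyl)-2-oxoethyl]triphenylphosphonium chloride F8. Aqueous NaHCO3 converts F8 into the free-phenol ylide 1-(2,4-dihydroxyphenyl)-2-(triphenyl-λ5-phosphanylidene)ethan-1-one F9. Wittig reaction of F7 with F9 (THF, 60 °C, no added base) should give 18 directly.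

**Further compounds**
F1 | step 6 | 1-[2,4-bis(methoxymethoxy)phenyl]-2-diazoethan-1-one | COCOc1ccc(C(=O)C=[N+]=[N-])c(OCOC)c1
F2 | step 6 | 3-iodo-4-{[4-(methoxymethoxy)phenyl]methoxy}benzaldehyde | O=Cc1ccc(OCc2ccc(OCOC)cc2)c(I)c1
F3 | step 6 | 1-[2,4-bis(methoxymethoxy)phenyl]-2-diazo-2-(5-formyl-2-{[4-(methoxymethoxy)phenyl]methoxy}phenyl)ethan-1-one | COCOc1ccc(C(=O)C(=[N+]=[N-])c2cc(C=O)ccc2OCc2ccc(OCOC)cc2)c(OCOC)c1
F4 | step 6 | (2S,3R)-3-[2,4-bis(methoxymethoxy)benzoyl]-2-[4-(methoxymethoxy)phenyl]-2,3-dihydro-1-benzofuran-5-carbaldehyde | O=Cc1ccc2c(c1)[C@@H](C(=O)c1ccc(OCOC)cc1OCOC)[C@@H](c1ccc(OCOC)cc1)O2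
F5 | step 7 | [(2R,3R)-5-(1,3-dioxolan-2-yl)-2-[4-(methoxymethoxy)phenyl]-2-(4,4,5,5-tetramethyl-1,3,2-dioxaborolan-2-yl)-2,3-dihydro-1-benzofuran-3-yl][2,4-bis(methoxymethoxy)phenyl]methanone | C1COC(O1)c1ccc2c(c1)[C@@H](C(=O)c1ccc(OCOC)cc1OCOC)[C@](B1OC(C)(C)C(C)(C)O1)(c1ccc(OCOC)cc1)O2
F6 | step 7 | [(2S,3R)-5-(1,3-dioxolan-2-yl)-2-[4-(methoxymethoxy)phenyl]-2,3-dihydro-1-benzofuran-3-yl][2,4-bis(methoxymethoxy)phenyl]methanone | C1COC(O1)c1ccc2c(c1)[C@@H](C(=O)c1ccc(OCOC)cc1OCOC)[C@@H](c1ccc(OCOC)cc1)O2
F7 | step 11 | (2S,3S)-3-(2,4-dihydroxybenzoyl)-2-(4-hydroxyphenyl)-2,3-dihydro-1-benzofuran-5-carbaldehyde | O=Cc1ccc2c(c1)[C@H](C(=O)c1ccc(O)cc1O)[C@@H](c1ccc(O)cc1)O2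
F8 | step 11 | [2-(2,4-dihydroxyphenyl)-2-oxoethyl]triphenylphosphonium chloride | O=C(C[P+](c1ccccc1)(c1ccccc1)c1ccccc1)c1ccc(O)cc1O.[Cl-]
F9 | step 11 | 1-(2,4-dihydroxyphenyl)-2-(triphenyl-λ5-phosphanylidene)ethan-1-one | O=C(C=P(c1ccccc1)(c1ccccc1)c1ccccc1)c1ccc(O)cc1O
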